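No J can appear before G has gone through Q, X and L in turn, so expect a lag in J.

    X → L (k1 = 0.0024 /s)
    L ⇌ J (K2 = 0.80, k2 = 0.0028 /s)
    G ⇌ Q (K3 = 0.70, k3 = 0.059 /s)
    L ⇌ E (K4 = 8.8, k4 = 0.058 /s)
    Q → X (k5 = 0.39 /s)
    D ⇌ J, rate k6*(cs6 - [J]) while solid is left; crystals form when [J] > cs6 (cs6 = 5.9 mM, k6 = 2.3 /s)

| setting | zeta | alpha | epsilon | gamma |
|---|---|---|---|---|
| G | 0.0025 M | 0.0050 M | 0.010 M | 0.020 M |
| time | 40 s | 40 s | 40 s | 40 s |

1. [J] (only what is free in solution) at the end for zeta, alpha, epsilon, gamma, in this order
2. how the row runs (rises all the way / rises, then falls / falls, then rises / falls all the way / hardly changes)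

- amounts and yields of J count D too
- given per volume of solution although it is solid: D
- the concentration of J that is asked is that of its free form alone
- "hardly changes" means that all values lie within two and a half points (for a concentration: within two and a half percent of the largest)
- run time (zeta): 40 s

You asked for a quick number, so here is mine, solved at both ends and joined. Reckon per unit of charge and scale last, since the steps in solution are first order and crystals need a free J above 5.9 mM.

At the front end, Q goes on faster than it falls back, so treat it as a passage. G then empties into X with the effective constant kG = 0.0485 /s, after a delay of 2.11 s, which leaves an effective time of 37.9 s.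

At the back end, L is fed from X at 0.0024 /s and leaves towards E and J with kL = 0.0608 /s. Drop the return from E, whose constant is smaller. J collects 0.0028 /s times the running integral of L.

Join the two by integrating the chain, and shave the result for the slow drain of X over about half the run. This gives the conversion y, 0.112%, the fraction of the charge standing as free J at the end. Multiply it by each charge: 2.79 µM, 5.58 µM, 0.0112 mM, 0.0223 mM. Even the top value lies far below the solubility. Each charge is twice the one before, so the row runs: rises all the way.

Your forecast reads 2.800 × 10⁻⁶ M, 5.600 × 10⁻⁶ M, 1.130 × 10⁻⁵ M, 2.260 × 10⁻⁵ M, and rises all the way, on the ground that the chain would “let only about 0.11% of G reach J in 40 s”. At gamma it stands a little above mine.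

The simulation gives 2.78 × 10⁻⁶ M, 5.56 × 10⁻⁶ M, 1.11 × 10⁻⁵ M, 2.22 × 10⁻⁵ M, and rises all the way.

Watch X: in zeta, G has a forward half-life of 12 s and X one of 4.8 min by its onward step, far longer, and X stands at 78.6% of the charge at 40.0 s, with J at 0.111% against y of 0.112%. Carried to gamma, y puts free J at 0.379% of the solubility, and the run there shows J at 0.111% of the charge and D at 0%.

(The rate constants are invented; the run is a simulation.)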